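**Plan** (cembrane numbering: C1 carries the isopropylidene C15, C2 and C9 are the ketones, C3/C4 the epoxide, C8 and C12 the methyl-bearing stereocentres)
1. Cuts: C5–C6 (ring bond, made as a C5=C6 olefin by metathesis and then hydrogenated), C1–C2 (allylchromium plus epoxy aldehyde, then oxidation and conjugation), C9–C10 (alkylborane plus thioester).
2. Forward: (R)-linalool supplies C10–C17, C20 and the acetate; its vinyl group is hydroborated and acylated with a C6–C9 thioester, its prenyl end is ene-chlorinated and joined through chromium to a C2–C5 epoxy aldehyde; oxidation and conjugation give the open-chain diene, which is closed to the 14-membered ring and hydrogenated.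
3. Stereochemistry: C12 from (R)-linalool, C8 from an Evans alkylation, C3/C4 from a Sharpless epoxidation of an E-allylic alcohol; the two centres made in the chromium coupling are erased, and no stereocentre is made after the fragments are joined.
4. Enabling feature: C5 and C6 are plain methylenes, C5 sitting on the fully substituted oxirane carbon C4, and the only other C=C, the exocyclic C1=C15, is tetrasubstituted and conjugated to the C2 ketone, so the open-chain precursor has exactly two metathesis-active olefins and needs no protecting group.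

Key step: step 11

Remark: commercial (R)-(−)-linalool of high enantiomeric purity is assumed.

Step 1
Reactants: 1 (R)-(−)-linalool
Product: 2 (3R)-3,7-dimethylocta-1,6-dien-3-yl acetate
Conditions: Ac2O, Et3N, DMAP (cat.), CH2Cl2, rt
Reagents that add atoms: acetic anhydride, CC(=O)OC(C)=O
Why: DMAP-catalysed acylation of the tertiary allylic alcohol under basic conditions avoids ionisation, so C12 keeps the R configuration of linalool and the acetate of the target is in place from the start.

Step 2
Reactants: 3 (4R)-4-benzyl-3-propanoyl-1,3-oxazolidin-2-one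
Product: 5 (4R)-4-benzyl-3-[(2S)-2-methylpent-4-enoyl]-1,3-oxazolidin-2-one, via sodium Z-enolate 4 (not isolated)
Conditions: NaN(SiMe3)2, THF, −78 °C; allyl iodide, −78 → −40 °C
Reagents that add atoms: allyl iodide, C=CCI
Why: Evans asymmetric alkylation, in which the chelated Z-enolate is allylated on the face opposite the benzyl group of the (R)-auxiliary, should set C8 as S.

Step 3
Reactants: 5 (4R)-4-benzyl-3-[(2S)-2-methylpent-4-enoyl]-1,3-oxazolidin-2-one
Product: 6 S-ethyl (2S)-2-methylpent-4-enethioate
Conditions: EtSH, n-BuLi, THF, 0 °C; aq NH4Cl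
Reagents that add atoms: ethanethiol, CCS
Why: Transthioesterification of the N-acyloxazolidinone by lithium ethanethiolate at the exocyclic carbonyl should give the thioester without epimerisation and return the auxiliary.

Step 4
Reactants: 2 (3R)-3,7-dimethylocta-1,6-dien-3-yl acetate; 6 S-ethyl (2S)-2-methylpent-4-enethioate
Product: 8 (6R,10S)-2,6,10-trimethyl-9-oxotrideca-2,12-dien-6-yl acetate, via B-alkyl-9-BBN borane 7 (not isolated)
Conditions: 9-BBN (slightly less than 1 equiv per 2), THF, 0 °C → rt; then 6, Pd(PPh3)4 (5 mol %), CuTC [Cu(O2C-C4H3S), 1.5 equiv], Cs2CO3, THF, 45 °C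
Reagents that add atoms: none
Why: 9-BBN hydroborates only the monosubstituted vinyl group (anti-Markovnikov, trisubstituted olefin untouched) and the B-alkyl variant of the Liebeskind–Srogl thioester–organoboron coupling should join C10 to C9 as a ketone without over-addition, leaving the tertiary acetate, the allyl group and C8 intact.

Step 5
Reactants: 8 (6R,10S)-2,6,10-trimethyl-9-oxotrideca-2,12-dien-6-yl acetate
Product: 9 (6S,10S)-3-chloro-2,6,10-trimethyl-9-oxotrideca-1,12-dien-6-yl acetate (both C3 epimers; the descriptor at C6 changes by priority only)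
Conditions: Ca(OCl)2, solid CO2, CH2Cl2/H2O, 0 °C
Reagents that add atoms: calcium hypochlorite, [Ca+2].[O-]Cl.[O-]Cl
Why: Ene-type allylic chlorination by HOCl is selective for the electron-rich trisubstituted prenyl olefin over the terminal allyl group and gives the 3-chloro-2-methyl-1-alkene needed to functionalise C1; the new C–Cl centre is destroyed later.

Step 6
Reactants: 10 (2E)-3-methylpent-2-en-4-yn-1-ol
Product: 11 [(2S,3S)-3-ethynyl-3-methyloxiran-2-yl]methanol
Conditions: Ti(OiPr)4 (10 mol %), L-(+)-diethyl tartrate (12 mol %), t-BuOOH, 4 Å MS, CH2Cl2, −20 °C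
Reagents that add atoms: tert-butyl hydroperoxide, CC(C)(C)OO
Why: Sharpless asymmetric epoxidation; 10 has the substitution pattern of geraniol (methyl cis and the larger group trans to CH2OH), so L-(+)-tartrate should deliver oxygen to the face that gives (2S,3S)-epoxygeraniol from geraniol, which fixes C3 and C4, while the E geometry gives the trans relation of the two ring bonds.

Step 7
Reactants: 11 [(2S,3S)-3-ethynyl-3-methyloxiran-2-yl]methanol
Product: 12 [(2S,3S)-3-ethenyl-3-methyloxiran-2-yl]methanol
Conditions: H2 (1 atm), Lindlar catalyst (Pd/CaCO3 poisoned with Pb(OAc)2), quinoline, Et2O, 0 °C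
Reagents that add atoms: none
Why: Lindlar semihydrogenation of the terminal alkyne should stop at the vinyl group and leave the oxirane and both stereocentres untouched.

Step 8
Reactants: 12 [(2S,3S)-3-ethenyl-3-methyloxiran-2-yl]methanol
Product: 13 (2R,3S)-3-ethenyl-3-methyloxirane-2-carbaldehyde
Conditions: Dess–Martin periodinane, NaHCO3, CH2Cl2, 0 °C → rt; used at once as a solution
Reagents that add atoms: none
Why: Buffered Dess–Martin oxidation of the primary epoxy alcohol gives the volatile epoxy aldehyde without touching the oxirane (the descriptor at C2 changes by priority only).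

Step 9
Reactants: 9 (6S,10S)-3-chloro-2,6,10-trimethyl-9-oxotrideca-1,12-dien-6-yl acetate; 13 (2R,3S)-3-ethenyl-3-methyloxirane-2-carbaldehyde
Product: 15 (5R,9S)-1-[(2S,3S)-3-ethenyl-3-methyloxiran-2-yl]-1-hydroxy-5,9-dimethyl-8-oxo-2-(prop-1-en-2-yl)dodec-11-en-5-yl acetate (C1/C2 diastereomers of the chain), via allylchromium dichloride 14 (not isolated)
Conditions: CrCl2 (4 equiv), THF/DMF, 0 °C → rt, 9 and 13 added together, no iodide additive
Reagents that add atoms: none
Why: Nozaki–Hiyama allylation, in which the allylchromium reagent adds through its substituted γ-carbon (C1) to the aldehyde only (ketone, acetate and terminal olefins tolerated), forges C1–C2; the configurations at C1 and C2 do not matter because both centres become trigonal in step 10.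

Step 10
Reactants: 15 (5R,9S)-1-[(2S,3S)-3-ethenyl-3-methyloxiran-2-yl]-1-hydroxy-5,9-dimethyl-8-oxo-2-(prop-1-en-2-yl)dodec-11-en-5-yl acetate
Product: 17 (5R,9S)-1-[(2R,3S)-3-ethenyl-3-methyloxiran-2-yl]-5,9-dimethyl-1,8-dioxo-2-(propan-2-ylidene)dodec-11-en-5-yl acetate, via deconjugated diketone 16 (not isolated)
Conditions: Dess–Martin periodinane, NaHCO3, CH2Cl2, 0 °C; then DBU (0.3 equiv), CH2Cl2, 0 °C → rt
Reagents that add atoms: none
Why: Oxidation gives the deconjugated ketone, whose C1–H is both α to the ketone and allylic, so catalytic DBU should move the double bond into conjugation (isopulegone-to-pulegone type prototropy) to the tetrasubstituted isopropylidene enone while the much less acidic C8–H and the oxirane C–H stay untouched.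

Step 11
Reactants: 17 (5R,9S)-1-[(2R,3S)-3-ethenyl-3-methyloxiran-2-yl]-5,9-dimethyl-1,8-dioxo-2-(propan-2-ylidene)dodec-11-en-5-yl acetate
Product: 18 (1R,6R,10S,14S)-6,10,14-trimethyl-2,9-dioxo-3-(propan-2-ylidene)-15-oxabicyclo[12.1.0]pentadec-12-en-6-yl acetate (E/Z mixture)
Conditions: second-generation Hoveyda–Grubbs catalyst RuCl2(H2IMes)(=CH-C6H4-2-OiPr) (10 mol %, in portions), toluene (1 mM), 80 °C, argon sparge
Reagents that add atoms: none
Why: The ruthenium alkylidene should load onto the unhindered allyl terminus at C6 by [2+2] cycloaddition and cycloreversion (Chauvin mechanism), and the resulting carbene then engages the vinyl group on C4 intramolecularly, so that a second metallacyclobutane collapses to the C5=C6 double bond and ethylene, whose removal makes the closure irreversible. The closest known reaction type is macrocyclic ring-closing metathesis of α,ω-dienes, including dienes with a vinyl oxirane or a fully substituted allylic carbon at one terminus. One ring is closed, the 14-membered carbocycle, by end-to-end union of the two terminal olefins (a macrocyclisation; the oxirane is already present and becomes the fused three-membered ring). No stereocentre is created: C3, C4, C8 and C12 are carried in unchanged, and the E/Z geometry of the new olefin is irrelevant because step 12 saturates it. The step needs chemoselectivity among three C=C bonds and ring closure over oligomerisation; the first is secured by the substrate, whose only other olefin, C1=C15, is tetrasubstituted and conjugated to the C2 ketone and therefore inert to the carbene, and the second by high dilution, helped by the trigonal C1, C2 and C9 and the oxirane, which limit the chain's freedom. The ketones, the tertiary acetate and the epoxide are not expected to react with the catalyst.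

Step 12
Reactants: 18 (1R,6R,10S,14S)-6,10,14-trimethyl-2,9-dioxo-3-(propan-2-ylidene)-15-oxabicyclo[12.1.0]pentadec-12-en-6-yl acetate
Product: 19 (1R,6R,10S,14S)-6,10,14-trimethyl-2,9-dioxo-3-(propan-2-ylidene)-15-oxabicyclo[12.1.0]pentadecan-6-yl acetate (CNP0229580.1)
Conditions: H2 (3 atm), RhCl(PPh3)3 (20 mol %), benzene, rt
Reagents that add atoms: none
Why: Homogeneous hydrogenation with RhCl(PPh3)3 should saturate the 1,2-disubstituted ring olefin (both isomers) but not the tetrasubstituted enone C=C or the ketones, and being neutral it should spare the allylic epoxide; a diimide reduction is avoided because the hydrazine it generates could trigger a Wharton reaction of the epoxy ketone.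

**Compound list**
1 | (R)-(−)-linalool, (3R)-3,7-dimethylocta-1,6-dien-3-ol | C=C[C@](C)(O)CCC=C(C)C | starting material
2 | (3R)-3,7-dimethylocta-1,6-dien-3-yl acetate | C=C[C@](C)(OC(C)=O)CCC=C(C)C | intermediate
3 | (4R)-4-benzyl-3-propanoyl-1,3-oxazolidin-2-one | CCC(=O)N1[C@H](Cc2ccccc2)COC1=O | starting material
4 | sodium Z-enolate of 3 | C/C=C(\[O-])N1[C@H](Cc2ccccc2)COC1=O.[Na+] | intermediate
5 | (4R)-4-benzyl-3-[(2S)-2-methylpent-4-enoyl]-1,3-oxazolidin-2-one | C=CC[C@H](C)C(=O)N1[C@H](Cc2ccccc2)COC1=O | intermediate
6 | S-ethyl (2S)-2-methylpent-4-enethioate | C=CC[C@H](C)C(=O)SCC | intermediate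
7 | (3S)-1-(9-borabicyclo[3.3.1]nonan-9-yl)-3,7-dimethyloct-6-en-3-yl acetate | C12CCCC(CCC1)B2CC[C@](C)(OC(C)=O)CCC=C(C)C | intermediate
8 | (6R,10S)-2,6,10-trimethyl-9-oxotrideca-2,12-dien-6-yl acetate | C=CC[C@H](C)C(=O)CC[C@](C)(OC(C)=O)CCC=C(C)C | intermediate
9 | (6S,10S)-3-chloro-2,6,10-trimethyl-9-oxotrideca-1,12-dien-6-yl acetate (C3 epimers) | C=CC[C@H](C)C(=O)CC[C@](C)(OC(C)=O)CCC(Cl)C(C)=C | intermediate
10 | (2E)-3-methylpent-2-en-4-yn-1-ol | C#C/C(C)=C/CO | starting material
11 | [(2S,3S)-3-ethynyl-3-methyloxiran-2-yl]methanol | C#C[C@]1(C)O[C@H]1CO | intermediate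
12 | [(2S,3S)-3-ethenyl-3-methyloxiran-2-yl]methanol | C=C[C@]1(C)O[C@H]1CO | intermediate
13 | (2R,3S)-3-ethenyl-3-methyloxirane-2-carbaldehyde | C=C[C@]1(C)O[C@H]1C=O | intermediate
14 | [(6R,10S)-6-acetoxy-2,6,10-trimethyl-9-oxotrideca-2,12-dien-1-yl]chromium dichloride (trivalent chromium, E/Z) | C=CC[C@H](C)C(=O)CC[C@](C)(OC(C)=O)CCC=C(C)C[Cr](Cl)Cl | intermediate
15 | (5R,9S)-1-[(2S,3S)-3-ethenyl-3-methyloxiran-2-yl]-1-hydroxy-5,9-dimethyl-8-oxo-2-(prop-1-en-2-yl)dodec-11-en-5-yl acetate (C1/C2 diastereomers) | C=C[C@]1(C)O[C@H]1C(O)C(C(C)=C)CC[C@@](C)(OC(C)=O)CCC(=O)[C@@H](C)CC=C | intermediate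
16 | (5R,9S)-1-[(2R,3S)-3-ethenyl-3-methyloxiran-2-yl]-5,9-dimethyl-1,8-dioxo-2-(prop-1-en-2-yl)dodec-11-en-5-yl acetate (C2 epimers) | C=C[C@]1(C)O[C@H]1C(=O)C(C(C)=C)CC[C@@](C)(OC(C)=O)CCC(=O)[C@@H](C)CC=C | intermediate
17 | (5R,9S)-1-[(2R,3S)-3-ethenyl-3-methyloxiran-2-yl]-5,9-dimethyl-1,8-dioxo-2-(propan-2-ylidene)dodec-11-en-5-yl acetate | C=C[C@]1(C)O[C@H]1C(=O)C(=C(C)C)CC[C@@](C)(OC(C)=O)CCC(=O)[C@@H](C)CC=C | intermediate
18 | (1R,6R,10S,14S)-6,10,14-trimethyl-2,9-dioxo-3-(propan-2-ylidene)-15-oxabicyclo[12.1.0]pentadec-12-en-6-yl acetate (E/Z) | CC(=O)O[C@@]1(C)CCC(=O)[C@@H](C)CC=C[C@]2(C)O[C@H]2C(=O)C(=C(C)C)CC1 | intermediate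
19 | (1R,6R,10S,14S)-6,10,14-trimethyl-2,9-dioxo-3-(propan-2-ylidene)-15-oxabicyclo[12.1.0]pentadecan-6-yl acetate | CC(=O)O[C@@]1(C)CCC(=O)[C@@H](C)CCC[C@]2(C)O[C@H]2C(=O)C(=C(C)C)CC1 | target

**Step count:** 12 steps in total. Longest linear sequence: 8 steps (3 → 5 → 6 → 8 → 9 → 15 → 17 → 18 → 19, steps 2, 3, 4, 5, 9, 10, 11, 12).

**Steps most likely to fail**

Step 11. The carbene formed at C6 may be held back by chelation to the C9 carbonyl, or may fail to add to the vinyl group on the fully substituted C4, so that intermolecular metathesis to dimers and oligomers outruns ring closure. The fallback inverts the order of the two unions, so that the hindered olefin is engaged intermolecularly and the ring is closed at C1–C2. It sets out from 9 and 12 and returns at 18. Cross-metathesis of 9 with an excess of 12 (second-generation Grubbs catalyst RuCl2(=CHPh)(H2IMes)(PCy3), CH2Cl2, 40 °C) should give the E-configured hydroxy chloride F1, in which C5=C6 is already in place. Buffered Dess–Martin oxidation would give the epoxy aldehyde F2. Slow addition of F2 to CrCl2 in THF at high dilution should form the allylchromium dichloride F3, which closes the 14-membered ring by intramolecular Nozaki–Hiyama allylation to the macrocyclic homoallylic alcohol F4. Dess–Martin oxidation to the deconjugated macrocyclic ketone F5 and DBU equilibration as in step 10 would then give 18.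

Step 4. Transfer of the primary alkyl group from boron to palladium may be slow, and the carbonate base may erode the configuration at C8 of the thioester. The fallback replaces the organoboron coupling by a base-free organozinc (Fukuyama) coupling. It sets out from 2 and returns at 8. The borane 7 formed from 2 and 9-BBN would be oxidised with NaBO3·4H2O in THF/H2O to the primary alcohol F6, which is iodinated at once (I2, PPh3, imidazole) to the iodide F7 to forestall acetyl migration. Zinc insertion (Zn, DMA) should give the alkylzinc iodide F8, and coupling with 6 (PdCl2(PPh3)2, toluene, rt) would give 8.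

Step 9. Chromium may reduce or ring-open the vinyl oxirane of 13 by single-electron chemistry at the allylic C–O bond, or react sluggishly with the secondary chloride. The fallback uses a metal-free thermal allylboration. It sets out from 9 and returns at 15. Palladium-catalysed borylation of 9 (B2pin2, Pd2(dba)3, DMSO, 50 °C) should give the primary allyl pinacolboronate F9, which is purified free of palladium. Mixing F9 with 13 in toluene at rt should give, through a chair transition state and attack of the γ-carbon, the borate ester F10, and mild hydrolytic work-up would release 15.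

**Further compounds**
F1 | step 11 | cross-metathesis product of 9 and 12: E-olefin between C5 and C6, CH2OH at C2, allylic chloride at C1 (C1 epimers) | C=C(C)C(Cl)CC[C@@](C)(OC(C)=O)CCC(=O)[C@@H](C)C/C=C/[C@]1(C)O[C@H]1CO
F2 | step 11 | epoxy aldehyde from F1 | C=C(C)C(Cl)CC[C@@](C)(OC(C)=O)CCC(=O)[C@@H](C)C/C=C/[C@]1(C)O[C@H]1C=O
F3 | step 11 | allylchromium dichloride from F2 | Cl[Cr](Cl)CC(C)=CCC[C@@](C)(OC(C)=O)CCC(=O)[C@@H](C)C/C=C/[C@]1(C)O[C@H]1C=O
F4 | step 11 | macrocyclic homoallylic alcohol (C2 carbinol, isopropenyl on C1, C1/C2 diastereomers) | CC(=O)O[C@@]1(C)CCC(=O)[C@@H](C)C/C=C/[C@]2(C)O[C@H]2C(O)C(C(C)=C)CC1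
F5 | step 11 | macrocyclic deconjugated ketone (isopropenyl on C1) | CC(=O)O[C@@]1(C)CCC(=O)[C@@H](C)C/C=C/[C@]2(C)O[C@H]2C(=O)C(C(C)=C)CC1
F6 | step 4 | (3R)-1-hydroxy-3,7-dimethyloct-6-en-3-yl acetate | OCC[C@](C)(OC(C)=O)CCC=C(C)C
F7 | step 4 | (3R)-1-iodo-3,7-dimethyloct-6-en-3-yl acetate | ICC[C@](C)(OC(C)=O)CCC=C(C)C
F8 | step 4 | [(3R)-3-acetoxy-3,7-dimethyloct-6-en-1-yl]zinc iodide | I[Zn]CC[C@](C)(OC(C)=O)CCC=C(C)C
F9 | step 9 | (6R,10S)-2,6,10-trimethyl-9-oxo-1-(4,4,5,5-tetramethyl-1,3,2-dioxaborolan-2-yl)trideca-2,12-dien-6-yl acetate (E/Z) | C=CC[C@H](C)C(=O)CC[C@](C)(OC(C)=O)CCC=C(C)CB1OC(C)(C)C(C)(C)O1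
F10 | step 9 | pinacol borate ester of 15 | C=C[C@]1(C)O[C@H]1C(OB2OC(C)(C)C(C)(C)O2)C(C(C)=C)CC[C@@](C)(OC(C)=O)CCC(=O)[C@@H](C)CC=C
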